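The data come from a simulation for an exercise; scatter was added.

The amounts charged and the products read in the three earlier flasks, oak, elm and larch, stand here beside the flask we must foresee.

| setting | oak | elm | larch | flask |
|---|---|---|---|---|
| left-handed substrate | 1.5 M | 1.5 M | 0.75 M | 1.5 M |
| right-handed substrate | 1.5 M | 1.5 M | 0.75 M | 1.5 M |
| gas | 200 mM (held) | 200 mM (held) | 200 mM (held) | 200 mM (held) |
| catalyst | 11 mM | 24 mM | 16 mM | 16 mM |
| added ligand | 21 mM | 21 mM | 21 mM | 21 mM |
| remark | run made earlier | run made earlier | run made earlier |  |
| time |  |  |  | 15 min |

- oak (time / min: left-handed product / %, right-handed product / %): 1.00: 0, 2; 2.00: 2, 2; 5.00: 7, 6; 12.0: 14, 10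
- elm (time / min: left-handed product / %, right-handed product / %): 3.00: 5, 2; 6.00: 9, 3; 10.0: 12, 10; 12.0: 17, 10
- larch (time / min: left-handed product / %, right-handed product / %): 1.50: 4, 4; 4.00: 1, 5; 8.00: 13, 13; 12.0: 19, 15

(standard deviation of a reading: 2 percentage points)

- catalyst is single-handed; left-handed substrate and right-handed substrate are mirror images of each other, charged as a racemate, each of them at the stated concentration
- at the start none of the gas is in solution
- an excess is the difference of the two amounts in percent of their sum
- an excess is below zero if the other one leads

* excess of left-handed product over right-handed product in the product at 20 s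
* excess of left-handed product over right-handed product in the product at 15 min
* part of the left-handed substrate and right-handed substrate charged together that has reacted at 15 min

At 12.0 min the two products together read 24.0 % of the charged substrate in oak and 27.0 % in elm, although elm holds 2.18 times the c(catalyst) of oak, with substrate, gas and added ligand the same. From this pair we carry the catalyst exponent n = 0.151, the slope of ln(product) against ln c(catalyst) at a fixed time with the other charges held, and it stays a reading with the scatter of its four numbers.

Turning the question round, if the catalyst step were the rate-limiting step, the exponent would stand near one and elm would have read about 52.4 %, which is 25 percentage points from its reading, against a scatter of 2 points per reading; since n is so much less than one, we look for the limit elsewhere, most likely in the gas entering solution. The flask has the substrate charge of oak and a c(catalyst) of 16 mM, so oak's total, stretched in a straight line to 15 min and scaled with n, gives us 31.7 % reacted, whereas an exponent of one gives 43.6 %, which is more than our figure. The exponent says nothing of the excesses, and we commit to no number for them.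

The forecast, holding that “gas transfer largely limits the rate”, gives 30 % and 13 % for the two excesses and 31 % reacted.

The flask gives excesses of 25.9 % at 20 s and 10.7 % at 15 min, with 30.7 % reacted against our 31.7 %.

    left-handed product ⇌ right-handed product (k = 0.00110 s⁻¹)
    coupling partner + catalyst + left-handed substrate → catalyst + left-handed product (k = 0.840 L² mol⁻² s⁻¹)
    coupling partner + catalyst + right-handed substrate → catalyst + right-handed product (k = 0.490 L² mol⁻² s⁻¹)
    catalyst + added ligand ⇌ idle complex, settled at all times (K = 31.0 L mol⁻¹)
    left-handed substrate ⇌ right-handed substrate (k = 0.00220 s⁻¹)
    gas ⇌ coupling partner, rate k6*(csat - [coupling partner]) (kL = 0.00770 s⁻¹)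

At 15.0 min the flask makes coupling partner, the gas in solution, 1.02 times faster than it uses it, and c(coupling partner) stands at 0.0676 M against a saturation of 200 mM. We then put n to a second flask, like this one but with a c(catalyst) of 0.040 M: n gives 35.3 % reacted at 15 min, that flask gives 38.7 %, and the exponent reckoned between the two flasks is 0.253.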